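**Retrosynthetic overview**

- The strategy rests on C8, the only stereocentre. It carries H, the ether oxygen to C4' of ring B (the syringic acid ring) and the C9 hydroxymethyl group. It lies alpha to the C7 ketone on ring A, so it is labile in the target and epimerises freely once C9 is also a carbonyl.
- Oxidation-level disconnection: the C7 ketone goes back to a carbinol and C9 to an ethyl ester. The resulting syn hydroxy ester comes from the racemic C7-keto/C9-ester compound by Ru-catalysed transfer hydrogenation under dynamic kinetic resolution. C7 is only a temporary stereocentre and is oxidised away later.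
- Bond disconnections: C8–O (phenoxide of benzyl syringate plus a racemic alpha-chloride) and C8–C9 (Claisen acylation of O-benzylacetosyringone with diethyl carbonate).
- No ring is formed. Rings A and B are bought as acetosyringone and syringic acid, and both benzyl groups leave together in a neutral final hydrogenolysis.

Key step: step 6

Assumption: neolignan numbering is used (ring A carries C7–C8–C9, ring B carries primed atoms). The (S,S) catalyst series is assigned from the usual aryl-ketone model of this catalyst family, and the mirror-image complex would be used if correlation of the hydroxy ester showed the opposite sense.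

**Step 1**
Reactants: 1 syringic acid
Product: 2 benzyl syringate (benzyl 4-hydroxy-3,5-dimethoxybenzoate)
Conditions: BnBr (1.05 equiv), KHCO3 (1.2 equiv), DMF, 40 °C
Reagents that add atoms: benzyl bromide, BrCc1ccccc1
Why: Carboxylate O-alkylation (SN2 esterification), in which KHCO3 ionises the carboxylic acid but not the far less acidic, doubly ortho-flanked phenol, so benzylation should stop at the ester and leave O4' free for step 5.

**Step 2**
Reactants: 3 acetosyringone
Product: 4 4-O-benzylacetosyringone (1-[4-(benzyloxy)-3,5-dimethoxyphenyl]ethanone)
Conditions: BnBr (1.1 equiv), K2CO3, DMF, 60 °C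
Reagents that add atoms: benzyl bromide, BrCc1ccccc1
Why: Williamson ether synthesis, in which the acidic para-acyl phenol is ionised by K2CO3 and displaces bromide, masking O4 with a group that can be removed without acid or base at the end.

**Step 3**
Reactants: 4 4-O-benzylacetosyringone; 5 diethyl carbonate
Product: 7 ethyl 3-[4-(benzyloxy)-3,5-dimethoxyphenyl]-3-oxopropanoate, via sodium enolate 6 (not isolated)
Conditions: NaH (2.5 equiv), toluene, reflux; then 1 M HCl, 0 °C
Reagents that add atoms: none
Why: Crossed Claisen condensation (C-ethoxycarbonylation of the methyl ketone enolate) brings in C9 at the ester level, because diethyl carbonate cannot enolise and irreversible formation of the stabilised enolate 6 pulls the equilibrium to the product.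

**Step 4**
Reactants: 7 ethyl 3-[4-(benzyloxy)-3,5-dimethoxyphenyl]-3-oxopropanoate
Product: 8 racemic ethyl 3-[4-(benzyloxy)-3,5-dimethoxyphenyl]-2-chloro-3-oxopropanoate
Conditions: SO2Cl2 (1.0 equiv), CH2Cl2, 0 °C
Reagents that add atoms: sulfuryl chloride, O=S(=O)(Cl)Cl
Why: Electrophilic alpha-chlorination of the strongly enolised aroylacetate should consume one equivalent of SO2Cl2 faster than the acyl-deactivated ring A can react, and the new C8 centre is racemic, which is all the key step requires.

**Step 5**
Reactants: 8 racemic alpha-chloro beta-keto ester; 2 benzyl syringate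
Product: 9 racemic ethyl 3-[4-(benzyloxy)-3,5-dimethoxyphenyl]-2-{4-[(benzyloxy)carbonyl]-2,6-dimethoxyphenoxy}-3-oxopropanoate
Conditions: K2CO3 (1.5 equiv), acetone, reflux; aqueous citric acid work-up
Reagents that add atoms: none
Why: Williamson-type SN2 displacement of a doubly carbonyl-activated secondary chloride by the phenoxide of 2 forms the C8–O–C4' ether, a reaction type established for 2-chloro-3-oxo esters and phenols, and chloride is kept as the leaving group without iodide additive because it is the poorest positive-halogen donor toward an electron-rich phenoxide.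

**Step 6**
Reactants: 9 racemic alpha-aryloxy beta-keto ester
Product: 10 ethyl (2S,3R)-3-[4-(benzyloxy)-3,5-dimethoxyphenyl]-2-{4-[(benzyloxy)carbonyl]-2,6-dimethoxyphenoxy}-3-hydroxypropanoate (syn)
Conditions: RuCl[(S,S)-TsDPEN](p-cymene) (2 mol %), HCO2H–Et3N (5:2), CH2Cl2, 30 °C; chromatography or crystallisation to remove any anti isomer
Reagents that add atoms: none
Why: This is a Noyori–Ikariya asymmetric transfer hydrogenation run as a dynamic kinetic resolution, and the closest known case is the same catalyst family acting on alpha-alkoxy beta-keto esters of aryl ketones, which gives syn alpha-alkoxy beta-hydroxy esters. C8–H of 9 is flanked by the C7 ketone, the C9 ester and the aryloxy oxygen, so Et3N should interconvert the two enantiomers through the enol much faster than either is reduced. Formate turns the 16-electron Ru amide into the Ru–H/N–H species, which passes hydride to C7 and a proton to the ketone oxygen in a concerted outer-sphere six-membered transition state, forming only the C7–H bond and closing no ring. C7 is set by the catalyst, because the CH/pi contact between the p-cymene ligand and ring A exposes the Si face of the ketone to the (S,S) complex and gives 7R. C8 is set by matching, because only (S)-9 can present that face with its C8–OAr bond antiperiplanar to the incoming hydride (polar Felkin–Anh arrangement, no chelation in an outer-sphere process), so the racemate should drain into the syn-(2S,3R) ester while any C8 error appears as a separable anti diastereomer. The step also needs chemoselectivity for the ketone, which holds because this hydride donor leaves both esters and both benzyl groups untouched and the two alpha electron-withdrawing groups offset the deactivation by electron-rich ring A.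

**Step 7**
Reactants: 10 syn-(2S,3R) hydroxy ester
Product: 11 benzyl 4-({(1R,2R)-1-[4-(benzyloxy)-3,5-dimethoxyphenyl]-1,3-dihydroxypropan-2-yl}oxy)-3,5-dimethoxybenzoate (threo diol)
Conditions: NaBH4 (excess), THF–H2O (3:1), 0 °C to rt; aqueous NH4Cl
Reagents that add atoms: none
Why: Borohydride reduction of an activated ester works here because the alpha-aryloxy group raises the electrophilicity of the ethyl ester and the neighbouring C7 hydroxyl assists hydride delivery, whereas the conjugated electron-rich benzyl benzoate is inert, and C8 is untouched, its descriptor changing from S to R only because CH2OH ranks below C7.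

**Step 8**
Reactants: 11 threo diol
Product: 12 benzyl 4-({(2R)-1-[4-(benzyloxy)-3,5-dimethoxyphenyl]-3-hydroxy-1-oxopropan-2-yl}oxy)-3,5-dimethoxybenzoate
Conditions: DDQ (1.2 equiv), CH2Cl2, rt, dark; filtration, pH 7 phosphate wash, short neutral silica column
Reagents that add atoms: none
Why: DDQ dehydrogenation of an electron-rich benzylic alcohol abstracts hydride only from C7–H, where the para-alkoxy group of ring A stabilises the cation, so the primary C9 alcohol and the unactivated benzyl groups stay intact and the base-free medium keeps the now enolisable (R)-C8 centre from epimerising or losing formaldehyde by retro-aldol.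

**Step 9**
Reactants: 12 dibenzyl-protected ketone
Product: 13 4-{[(2R)-3-hydroxy-1-(4-hydroxy-3,5-dimethoxyphenyl)-1-oxopropan-2-yl]oxy}-3,5-dimethoxybenzoic acid (CNP0511559.1)
Conditions: H2 (1 atm), 10% Pd/C, EtOAc, rt, stopped after uptake of two equivalents
Reagents that add atoms: none
Why: Catalytic hydrogenolysis cleaves the benzyl aryl ether and the benzyl ester in one neutral operation, while the aryl ketone (deactivated by its para-oxygen donor) and the C8–O bond should survive one atmosphere of hydrogen, and C8 meets neither acid nor base.

**Compound list**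

1 | syringic acid | COc1cc(C(=O)O)cc(OC)c1O | starting material
2 | benzyl syringate | COc1cc(C(=O)OCc2ccccc2)cc(OC)c1O | intermediate
3 | acetosyringone | CC(=O)c1cc(OC)c(O)c(OC)c1 | starting material
4 | 4-O-benzylacetosyringone | CC(=O)c1cc(OC)c(OCc2ccccc2)c(OC)c1 | intermediate
5 | diethyl carbonate | CCOC(=O)OCC | starting material
6 | sodium (Z)-enolate of the beta-keto ester (not isolated) | CCOC(=O)/C=C(\[O-])c1cc(OC)c(OCc2ccccc2)c(OC)c1.[Na+] | intermediate
7 | ethyl 3-[4-(benzyloxy)-3,5-dimethoxyphenyl]-3-oxopropanoate | CCOC(=O)CC(=O)c1cc(OC)c(OCc2ccccc2)c(OC)c1 | intermediate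
8 | racemic ethyl 3-[4-(benzyloxy)-3,5-dimethoxyphenyl]-2-chloro-3-oxopropanoate | CCOC(=O)C(Cl)C(=O)c1cc(OC)c(OCc2ccccc2)c(OC)c1 | intermediate
9 | racemic alpha-aryloxy beta-keto ester | CCOC(=O)C(Oc1c(OC)cc(C(=O)OCc2ccccc2)cc1OC)C(=O)c1cc(OC)c(OCc2ccccc2)c(OC)c1 | intermediate
10 | syn-(2S,3R) alpha-aryloxy beta-hydroxy ester | COc1cc([C@@H](O)[C@@H](C(=O)OCC)Oc2c(OC)cc(C(=O)OCc3ccccc3)cc2OC)cc(OC)c1OCc1ccccc1 | intermediate
11 | (1R,2R) protected arylglycerol beta-aryl ether diol | COc1cc([C@@H](O)[C@@H](CO)Oc2c(OC)cc(C(=O)OCc3ccccc3)cc2OC)cc(OC)c1OCc1ccccc1 | intermediate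
12 | (R) dibenzyl-protected ketone | COc1cc(C(=O)[C@@H](CO)Oc2c(OC)cc(C(=O)OCc3ccccc3)cc2OC)cc(OC)c1OCc1ccccc1 | intermediate
13 | CNP0511559.1, (R) | COc1cc(C(=O)[C@@H](CO)Oc2c(OC)cc(C(=O)O)cc2OC)cc(OC)c1O | target

**Total step count:** 9
**Longest linear sequence:** 8 (steps 2 to 9, from acetosyringone). Step 1 is a one-step side arm.

**Steps most likely to fail**

**Step 6.** Hydride transfer to a ketone crowded by the 2,6-dimethoxyaryloxy group may be slow enough for the mismatched enantiomer to be reduced too. This would show as poor syn/anti selection or eroded facial control. The fallback replaces catalytic reduction with an auxiliary-controlled Evans syn-aldol. It sets out from 2 and comes back at 11.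
- Phenol 2 would be O-alkylated with tert-butyl bromoacetate (K2CO3, acetone) to benzyl 4-(2-tert-butoxy-2-oxoethoxy)-3,5-dimethoxybenzoate F1.
- The tert-butyl ester would be cleaved with TFA in CH2Cl2 to {4-[(benzyloxy)carbonyl]-2,6-dimethoxyphenoxy}acetic acid F2.
- This acid would be coupled through its pivaloyl mixed anhydride (PivCl, Et3N, LiCl, THF) with (S)-4-benzyloxazolidin-2-one to the aryloxyacetyl imide F3.
- The Z boron enolate of the imide (Bu2BOTf, iPr2NEt, CH2Cl2, −78 °C) would add to 4-benzyloxy-3,5-dimethoxybenzaldehyde F4 (bought, or made from syringaldehyde under the conditions of step 2). Addition through a Zimmerman–Traxler chair should give the syn-aldol imide F5, whose (2S,3R) configuration is dictated by the (4S) auxiliary.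
- NaBH4 in THF–H2O then removes the auxiliary reductively and gives diol 11.

**Step 5.** Three processes could compete with substitution by the hindered phenoxide: deprotonation of the chloride to an unreactive enolate, chlorine transfer to the phenoxide, and retro-Claisen cleavage. The fallback forms the C8–O bond by carbenoid insertion instead of SN2. It sets out from 7 and comes back at 9. Regitz diazo transfer to 7 (4-acetamidobenzenesulfonyl azide, Et3N, MeCN) would give ethyl 3-[4-(benzyloxy)-3,5-dimethoxyphenyl]-2-diazo-3-oxopropanoate F6. Slow addition of this compound to phenol 2 and Rh2(OAc)4 (1 mol %) in CH2Cl2 at reflux should give 9 by rhodium-carbenoid O–H insertion, which needs no base and no halide.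

**Step 9.** Over-reduction of the aryl ketone, reductive cleavage of the C8–O bond alpha to the ketone, or slow loss of configuration during prolonged contact with the catalyst could erode the product. The fallback reverses the order of deprotection and oxidation, so the labile ketone is made in the very last operation and never meets Pd and H2. It sets out from 11 and comes back at 13. Hydrogenolysis of diol 11 (H2, Pd/C, EtOAc–EtOH) would give 4-{[(1R,2R)-1,3-dihydroxy-1-(4-hydroxy-3,5-dimethoxyphenyl)propan-2-yl]oxy}-3,5-dimethoxybenzoic acid F7. DDQ in 1,4-dioxane at rt, a known selective oxidation of para-hydroxybenzylic alcohols, would then convert its C7 carbinol into the ketone of 13.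

**Further compounds**

F1 | step 6 | benzyl 4-(2-tert-butoxy-2-oxoethoxy)-3,5-dimethoxybenzoate | CC(C)(C)OC(=O)COc1c(OC)cc(C(=O)OCc2ccccc2)cc1OC
F2 | step 6 | {4-[(benzyloxy)carbonyl]-2,6-dimethoxyphenoxy}acetic acid | OC(=O)COc1c(OC)cc(C(=O)OCc2ccccc2)cc1OC
F3 | step 6 | aryloxyacetyl imide of (S)-4-benzyloxazolidin-2-one | O=C1OC[C@H](Cc2ccccc2)N1C(=O)COc1c(OC)cc(C(=O)OCc2ccccc2)cc1OC
F4 | step 6 | 4-benzyloxy-3,5-dimethoxybenzaldehyde | O=Cc1cc(OC)c(OCc2ccccc2)c(OC)c1
F5 | step 6 | syn-aldol imide, (2S,3R) in the acyl chain, (4S) in the auxiliary | O=C1OC[C@H](Cc2ccccc2)N1C(=O)[C@@H](Oc1c(OC)cc(C(=O)OCc2ccccc2)cc1OC)[C@H](O)c1cc(OC)c(OCc2ccccc2)c(OC)c1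
F6 | step 5 | ethyl 3-[4-(benzyloxy)-3,5-dimethoxyphenyl]-2-diazo-3-oxopropanoate | CCOC(=O)C(=[N+]=[N-])C(=O)c1cc(OC)c(OCc2ccccc2)c(OC)c1
F7 | step 9 | 4-{[(1R,2R)-1,3-dihydroxy-1-(4-hydroxy-3,5-dimethoxyphenyl)propan-2-yl]oxy}-3,5-dimethoxybenzoic acid | COc1cc([C@@H](O)[C@@H](CO)Oc2c(OC)cc(C(=O)O)cc2OC)cc(OC)c1O
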